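## Retrosynthetic overview

1. The plan rests on the ring A array C14H2=C7–C8–C9–C10(Br), which lies beside the vicinal quaternary pair C6 (spiro) and C11 (CMe2). With Br traced back to an inverted OH, this array is what an isopropenyl group on C6 leaves after its CH2 opens a terminal C9–C10 oxirane and its CH3 gives up a proton (C8–C9 disconnection).
2. Ring B comes first, as a purchased six-membered ring (cyclohexane-1,2-dione monoketal). The C6–C11 bond is made on it by an Ireland–Claisen rearrangement that relays a CBS-set C2 carbinol to C6.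
3. The C10 oxirane is grown from the Claisen acid (MeLi, alpha-bromination, second CBS reduction, closure), so no oxidant has to choose among the three alkenes.
4. Ring A is closed second (step 11). After that, C10–OH becomes C10–Br with inversion, and ring B is finished: enone, C2=C3(Me) alkene, epoxide anti to C7, diaxial chlorohydrin, tertiary bromide.

Key step: step 11

Assumption: 1,4-dioxaspiro[4.5]decan-6-one is taken as a catalogue compound; chamigrene numbering is used for all atoms (spiro C6; ring A C6–C7(=C14)–C8–C9–C10–C11(Me2); ring B C1–C2–C3(C15)–C4–C5–C6).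

## Route

Step 1
Reactants: 1 1,4-dioxaspiro[4.5]decan-6-one
Product: 3 1,4-dioxaspiro[4.5]dec-7-en-6-one, via lithium enolate 2 (not isolated)
Conditions: LiN(i-Pr)2, THF, −78 °C; then PhS(Cl)=N-t-Bu, −78 °C
Reagents that add atoms: none
Why: Mukaiyama dehydrogenation with the sulfinimidoyl chloride: the ketal carbon blocks one side so only one enolate can form, its sulfur adduct collapses by a five-centre syn elimination already at −78 °C, and the base-only medium leaves the dioxolane intact.

Step 2
Reactants: 3 1,4-dioxaspiro[4.5]dec-7-en-6-one; 4 isopropenylmagnesium bromide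
Product: 5 (±)-trimethyl{[8-(prop-1-en-2-yl)-1,4-dioxaspiro[4.5]dec-6-en-6-yl]oxy}silane
Conditions: 4, CuBr·SMe2 (10 mol %), Me3SiCl, THF, −78 °C
Reagents that add atoms: isopropenylmagnesium bromide 4, CC(=C)[Mg]Br; chlorotrimethylsilane, C[Si](C)(C)Cl
Why: Copper-catalysed conjugate addition of the alkenyl Grignard reagent, accelerated by Me3SiCl, which also fixes the enolate regiospecifically as its silyl ether; the new stereocentre (later C6) is racemic here and is erased in step 3.

Step 3
Reactants: 5 (±)-silyl enol ether
Product: 6 8-(prop-1-en-2-yl)-1,4-dioxaspiro[4.5]dec-7-en-6-one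
Conditions: Pd(OAc)2 (10 mol %), O2 (1 atm), DMSO, 23 °C
Reagents that add atoms: none
Why: Saegusa–Ito oxidation in its catalytic, O2-driven form: the oxa-allyl palladium species can only lose the hydrogen at the isopropenyl-bearing carbon, which restores the enone with the isopropenyl group in the beta position under neutral conditions.

Step 4
Reactants: 6 8-(prop-1-en-2-yl)-1,4-dioxaspiro[4.5]dec-7-en-6-one
Product: 7 (6S)-8-(prop-1-en-2-yl)-1,4-dioxaspiro[4.5]dec-7-en-6-ol
Conditions: (R)-2-methyl-CBS-oxazaborolidine (20 mol %), catecholborane, toluene, −78 °C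
Reagents that add atoms: none
Why: Corey–Bakshi–Shibata reduction: the fully substituted ketal carbon acts as the large flank and the vinylic CH as the small one, so the (R)-catalyst should deliver hydride to give the (6S)-alcohol (chamigrene C2), and catecholborane at low temperature reduces 1,2 without touching the diene.

Step 5
Reactants: 7 (6S)-allylic alcohol; 8 isobutyryl chloride
Product: 9 (6S)-8-(prop-1-en-2-yl)-1,4-dioxaspiro[4.5]dec-7-en-6-yl 2-methylpropanoate
Conditions: 8, Et3N, DMAP (cat.), CH2Cl2, 0 → 23 °C
Reagents that add atoms: isobutyryl chloride 8, CC(C)C(=O)Cl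
Why: DMAP-catalysed acylation of a secondary alcohol, which does not touch the C–O stereocentre.

Step 6
Reactants: 9 (6S)-isobutyrate
Product: 12 2-methyl-2-[(8S)-8-(prop-1-en-2-yl)-1,4-dioxaspiro[4.5]dec-6-en-8-yl]propanoic acid, via silyl ketene acetal 10 (not isolated), via trimethylsilyl ester 11 (not isolated)
Conditions: LiN(i-Pr)2, THF, −78 °C; Me3SiCl, −78 → 23 °C, then 65 °C; aq. NaOH, then citric acid to pH 4
Reagents that add atoms: chlorotrimethylsilane, C[Si](C)(C)Cl (silicon only in 10 and 11, lost on work-up)
Why: Ireland–Claisen rearrangement: the tetrasubstituted, geometry-free silyl ketene acetal delivers its CMe2 terminus to C6 across the ring face that carries the C2–O bond (suprafacial [3,3] shift), so the C2 configuration is relayed to the quaternary C6 (S), the C6–C11 bond joins the two quaternary carbons, and the alkene moves to C1=C2.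

Step 7
Reactants: 12 Claisen acid
Product: 13 3-methyl-3-[(8S)-8-(prop-1-en-2-yl)-1,4-dioxaspiro[4.5]dec-6-en-8-yl]butan-2-one
Conditions: MeLi (3.5 equiv), Et2O, 0 → 23 °C; inverse quench into aq. NH4Cl
Reagents that add atoms: methyllithium, [Li]C
Why: Ketone synthesis from a lithium carboxylate and methyllithium: the dilithium gem-diolate survives until the quench, crowding around C10 blocks a second addition, and ketal and alkenes are inert; the new methyl carbon is C9.

Step 8
Reactants: 13 methyl ketone
Product: 15 1-bromo-3-methyl-3-[(8S)-8-(prop-1-en-2-yl)-1,4-dioxaspiro[4.5]dec-6-en-8-yl]butan-2-one, via trimethylsilyl enol ether 14 (not isolated)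
Conditions: LiN(i-Pr)2, Me3SiCl, THF, −78 → 0 °C; pentane/aq. NaHCO3 wash; crude 14, NBS, THF, −78 °C
Reagents that add atoms: chlorotrimethylsilane, C[Si](C)(C)Cl (silicon only in 14); N-bromosuccinimide, O=C1CCC(=O)N1Br
Why: Kinetic silyl enol ether formation followed by electrophilic bromination: C11 is quaternary, so the methyl group is the only enolisable site, and the electron-rich enol ether takes up Br+ at −78 °C well ahead of the two hindered alkenes.

Step 9
Reactants: 15 bromomethyl ketone
Product: 16 (2R)-1-bromo-3-methyl-3-[(8S)-8-(prop-1-en-2-yl)-1,4-dioxaspiro[4.5]dec-6-en-8-yl]butan-2-ol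
Conditions: (R)-2-methyl-CBS-oxazaborolidine (50 mol %), catecholborane, toluene, −40 → −20 °C
Reagents that add atoms: none
Why: Corey–Bakshi–Shibata reduction of an alpha-halo ketone: tert-alkyl C11 is the large group and CH2Br the small one, so the (R)-catalyst should set C10 as (R) under reagent control, the remote C6 having little say, and catecholborane spares the alkenes.

Step 10
Reactants: 16 (R)-bromohydrin
Product: 17 (8S)-8-{2-[(2R)-oxiran-2-yl]propan-2-yl}-8-(prop-1-en-2-yl)-1,4-dioxaspiro[4.5]dec-6-ene
Conditions: K2CO3, MeOH, 0 → 23 °C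
Reagents that add atoms: none
Why: Intramolecular Williamson closure (3-exo-tet) of the bromohydrin; only the C9–Br bond is broken, so C10 stays (R).

Step 11
Reactants: 17 epoxy diene ketal
Product: 18 (6S,10S)-3,3-(ethylenedioxy)-15-norchamigra-1,7(14)-dien-10-ol (spiro[5.5]undecane; ring A with C7 exocyclic methylene, C10 OH, C11 gem-dimethyl; ring B with C1=C2 and C3 dioxolane)
Conditions: Me2AlCl (2.5 equiv), CH2Cl2, −78 → −20 °C; Et3N, then aq. potassium sodium tartrate
Reagents that add atoms: none
Why: Me2AlCl binds the oxirane oxygen, the isopropenyl CH2 (C8) attacks the primary oxirane carbon C9 from the rear of the C9–O bond, and the resulting tertiary C7 cation gives up a proton of its methyl group (C14) to an Al–CH3 bond (methane), which leaves the C10 aluminium alkoxide and no Brønsted acid that could move the new alkene or hydrolyse the ketal. The closest known reaction type is the Lewis-acid epoxide-initiated cation–olefin cyclisation that ends in proton loss (epoxy-ene cyclisation), run under the alkylaluminium halide conditions of carbonyl-ene chemistry. Ring A (C6–C7–C8–C9–C10–C11) closes through a chair-like array in the 6-endo mode at both partners (6-endo-tet at the oxirane, 6-endo-trig at the alkene), so both oxirane carbons become ring members, and the quaternary carbons C6 and C11 compress the chain and hold C8 next to C9. No stereocentre is created: the C10–O bond is never broken, so C10 keeps the arrangement set in step 9 (the descriptor changes from R to S only because C9 loses its oxygen), and C6 is a spectator. The step needs attack at C9 and not C10, secured by the neopentyl shielding of C10 by C11 and by the strained 5-endo geometry of the alternative, and it needs the isopropenyl group and not C1=C2 as nucleophile, secured because only C7 can carry a tertiary cation and C1=C2 is deactivated by the adjacent ketal. It also needs proton loss from C14 rather than C8, which rests on the easier access to the methyl hydrogens beside the crowded spiro carbon under kinetic, acid-free conditions, and it needs the dioxolane to survive, for which the extra Lewis acid and the low temperature are chosen.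

Step 12
Reactants: 18 spiro alcohol
Product: 19 (6S,10R)-10-bromo-3,3-(ethylenedioxy)-15-norchamigra-1,7(14)-diene
Conditions: CBr4, PPh3, 2,6-lutidine, toluene, 0 → 60 °C
Reagents that add atoms: tetrabromomethane, BrC(Br)(Br)Br
Why: Appel reaction: the alkoxyphosphonium ion is displaced by bromide in an SN2 step that inverts C10 from (S) to (R), should run through the ring A chair with the leaving group axial, and uses a non-polar solvent and buffered medium to hold back ionisation (methyl shift from C11) and ketal loss.

Step 13
Reactants: 19 bromo ketal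
Product: 20 (6S,10R)-10-bromo-15-norchamigra-1,7(14)-dien-3-one
Conditions: PPTS (cat.), THF–H2O (4:1), 50 °C
Reagents that add atoms: water, O
Why: Mild acid-catalysed hydrolysis of an allylic ketal, which ionises far more readily than the hindered exocyclic alkene is protonated; the neopentyl-type bromide is inert.

Step 14
Reactants: 20 bromo enone
Product: 22 (6S,10R)-10-bromo-15-norchamigra-2,7(14)-dien-3-yl trifluoromethanesulfonate, via lithium enolate 21 (not isolated)
Conditions: LiBH(s-Bu)3 (1.05 equiv), THF, −78 °C; then Comins' reagent, −78 → 0 °C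
Reagents that add atoms: N-(5-chloropyridin-2-yl)bis(trifluoromethanesulfonimide) (Comins' reagent), FC(F)(F)S(=O)(=O)N(c1ccc(Cl)cn1)S(=O)(=O)C(F)(F)F
Why: 1,4-Reduction of a beta-unsubstituted cyclohexenone by the bulky trialkylborohydride and O-triflation of the regiodefined enolate, which places the new double bond at C2=C3 and nowhere else; the shielded secondary bromide does not react at −78 °C.

Step 15
Reactants: 22 enol triflate
Product: 23 (6S,10R)-10-bromochamigra-2,7(14)-diene (10-bromo-beta-chamigrene)
Conditions: Me2Zn, Pd(PPh3)4 (5 mol %), THF, 0 → 23 °C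
Reagents that add atoms: dimethylzinc, C[Zn]C
Why: Negishi coupling: zerovalent palladium inserts into the alkenyl C–O(Tf) bond only, fast methyl transfer from zinc and reductive elimination give the C3 methyl group (C15), and the hindered alkyl bromide is not touched.

Step 16
Reactants: 23 10-bromo-beta-chamigrene
Product: 24 (2S,3R,6S,10R)-10-bromo-2,3-epoxychamigr-7(14)-ene (oxygen on the ring B face syn to C11 and anti to C7)
Conditions: m-CPBA (1.0 equiv), NaHCO3, CH2Cl2, −20 °C
Reagents that add atoms: 3-chloroperoxybenzoic acid, OOC(=O)c1cccc(Cl)c1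
Why: Prilezhaev epoxidation: the trisubstituted C2=C3 is more electron-rich and less shielded than C7=C14 next to the spiro carbon, and in the half-chair with bulky C11 pseudo-equatorial the pseudo-axial C7 arm covers one face, so oxygen should arrive anti to C7 and set C2 (S) and C3 (R).

Step 17
Reactants: 24 epoxide
Product: 25 (2R,3R,6S,10R)-10-bromo-2-chlorochamigr-7(14)-en-3-ol (Cl and OH trans-diaxial)
Conditions: Li2CuCl4, THF, 23 °C; aq. NaH2PO4/Na2HPO4 (pH 7)
Reagents that add atoms: dilithium tetrachlorocuprate, [Li+].[Li+].[Cu+2].[Cl-].[Cl-].[Cl-].[Cl-]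
Why: SN2-type halide opening under the Fürst–Plattner rule: the soft chloride attacks the secondary C2 rather than the tertiary C3, anti to oxygen and along the axial line of the chair that keeps C11 equatorial, which inverts C2 to (R) and leaves the C3–O bond untouched.

Step 18
Reactants: 25 chlorohydrin
Product: 26 (2R,3R,6S,10R)-3,10-dibromo-2-chlorochamigr-7(14)-ene (target)
Conditions: Me3SiBr (1.2 equiv), CH2Cl2, −40 → 0 °C
Reagents that add atoms: bromotrimethylsilane, C[Si](C)(C)Br
Why: Silyl bromide substitution of a tertiary alcohol (SN1 type with neighbouring-group help): the axial C3 oxygen is silylated and leaves antiperiplanar to the axial C2 chlorine, the chlorine-bridged cation is opened by bromide at the tertiary C3 from the face the oxygen left, and C3 should thus keep its arrangement (R, Br trans to Cl).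

## Compound list

1 | 1,4-dioxaspiro[4.5]decan-6-one | O=C1CCCCC12OCCO2 | starting material
2 | lithium enolate of 1 | [Li]OC1=CCCCC12OCCO2 | intermediate
3 | 1,4-dioxaspiro[4.5]dec-7-en-6-one | O=C1C=CCCC12OCCO2 | intermediate
4 | isopropenylmagnesium bromide | CC(=C)[Mg]Br | starting material
5 | (±)-trimethyl{[8-(prop-1-en-2-yl)-1,4-dioxaspiro[4.5]dec-6-en-6-yl]oxy}silane | C[Si](C)(C)OC1=CC(C(C)=C)CCC12OCCO2 | intermediate
6 | 8-(prop-1-en-2-yl)-1,4-dioxaspiro[4.5]dec-7-en-6-one | O=C1C=C(C(C)=C)CCC12OCCO2 | intermediate
7 | (6S)-8-(prop-1-en-2-yl)-1,4-dioxaspiro[4.5]dec-7-en-6-ol | O[C@H]1C=C(C(C)=C)CCC12OCCO2 | intermediate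
8 | isobutyryl chloride | CC(C)C(=O)Cl | starting material
9 | (6S)-8-(prop-1-en-2-yl)-1,4-dioxaspiro[4.5]dec-7-en-6-yl 2-methylpropanoate | CC(C)C(=O)O[C@H]1C=C(C(C)=C)CCC12OCCO2 | intermediate
10 | trimethylsilyl ketene acetal of 9 | CC(C)=C(O[Si](C)(C)C)O[C@H]1C=C(C(C)=C)CCC12OCCO2 | intermediate
11 | trimethylsilyl ester of 12 | CC(=C)[C@]1(C(C)(C)C(=O)O[Si](C)(C)C)CCC2(OCCO2)C=C1 | intermediate
12 | 2-methyl-2-[(8S)-8-(prop-1-en-2-yl)-1,4-dioxaspiro[4.5]dec-6-en-8-yl]propanoic acid | CC(=C)[C@]1(C(C)(C)C(=O)O)CCC2(OCCO2)C=C1 | intermediate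
13 | 3-methyl-3-[(8S)-8-(prop-1-en-2-yl)-1,4-dioxaspiro[4.5]dec-6-en-8-yl]butan-2-one | CC(=C)[C@]1(C(C)(C)C(C)=O)CCC2(OCCO2)C=C1 | intermediate
14 | trimethylsilyl enol ether of 13 | CC(=C)[C@]1(C(C)(C)C(=C)O[Si](C)(C)C)CCC2(OCCO2)C=C1 | intermediate
15 | 1-bromo-3-methyl-3-[(8S)-8-(prop-1-en-2-yl)-1,4-dioxaspiro[4.5]dec-6-en-8-yl]butan-2-one | CC(=C)[C@]1(C(C)(C)C(=O)CBr)CCC2(OCCO2)C=C1 | intermediate
16 | (2R)-1-bromo-3-methyl-3-[(8S)-8-(prop-1-en-2-yl)-1,4-dioxaspiro[4.5]dec-6-en-8-yl]butan-2-ol | CC(=C)[C@]1(C(C)(C)[C@@H](O)CBr)CCC2(OCCO2)C=C1 | intermediate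
17 | (8S)-8-{2-[(2R)-oxiran-2-yl]propan-2-yl}-8-(prop-1-en-2-yl)-1,4-dioxaspiro[4.5]dec-6-ene | CC(=C)[C@]1(C(C)(C)[C@@H]3CO3)CCC2(OCCO2)C=C1 | intermediate
18 | (6S,10S)-3,3-(ethylenedioxy)-15-norchamigra-1,7(14)-dien-10-ol | C=C1CC[C@H](O)C(C)(C)[C@]12CCC3(OCCO3)C=C2 | intermediate
19 | (6S,10R)-10-bromo-3,3-(ethylenedioxy)-15-norchamigra-1,7(14)-diene | C=C1CC[C@@H](Br)C(C)(C)[C@]12CCC3(OCCO3)C=C2 | intermediate
20 | (6S,10R)-10-bromo-15-norchamigra-1,7(14)-dien-3-one | C=C1CC[C@@H](Br)C(C)(C)[C@]12CCC(=O)C=C2 | intermediate
21 | lithium C2=C3 enolate from 20 | C=C1CC[C@@H](Br)C(C)(C)[C@]12CCC(O[Li])=CC2 | intermediate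
22 | (6S,10R)-10-bromo-15-norchamigra-2,7(14)-dien-3-yl trifluoromethanesulfonate | C=C1CC[C@@H](Br)C(C)(C)[C@]12CCC(OS(=O)(=O)C(F)(F)F)=CC2 | intermediate
23 | (6S,10R)-10-bromochamigra-2,7(14)-diene | C=C1CC[C@@H](Br)C(C)(C)[C@]12CCC(C)=CC2 | intermediate
24 | (2S,3R,6S,10R)-10-bromo-2,3-epoxychamigr-7(14)-ene | C=C1CC[C@@H](Br)C(C)(C)[C@]12CC[C@@]3(C)O[C@H]3C2 | intermediate
25 | (2R,3R,6S,10R)-10-bromo-2-chlorochamigr-7(14)-en-3-ol | C=C1CC[C@@H](Br)C(C)(C)[C@]12CC[C@@](C)(O)[C@H](Cl)C2 | intermediate
26 | (2R,3R,6S,10R)-3,10-dibromo-2-chlorochamigr-7(14)-ene | C=C1CC[C@@H](Br)C(C)(C)[C@]12CC[C@@](C)(Br)[C@H](Cl)C2 | target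

## Step count and risks

Total step count: 18. Longest linear sequence: 18 steps (1 to 26); 4 and 8 are bought and enter directly.

**Step 11 (closure of ring A).**
- What may go wrong:
  - chloride may be delivered from aluminium to C9;
  - the C10–O bond may ionise with a hydride or alkyl shift from C9 or C11;
  - the C10 oxygen may capture the C7 cation across the ring;
  - the C7 cation may rearrange by a 1,2-shift from the spiro carbon;
  - the proton may be lost from C8 instead of C14;
  - the Lewis acid may ionise the allylic ketal.
- Fallback: the same C8–C9 bond is made by enolate alkylation, setting out from bromohydrin 16 and coming back at 18. Silylation of 16 (t-BuMe2SiOTf, 2,6-lutidine, CH2Cl2) would give the silyl ether F1. Ozonolysis (O3, CH2Cl2–MeOH, −78 °C, then Me2S) should select the electron-richer 1,1-disubstituted alkene over the ketal-flanked C1=C2 and give the methyl ketone F2. KN(SiMe3)2 in THF (−78 → 0 °C) forms the only possible enolate, and a 6-(enolendo)-exo-tet displacement of the primary bromide would give the spiro ketone F3. Methylenation of the hindered carbonyl with Cp2TiMe2 (toluene, 80 °C) would give the silyl ether F4, and Bu4NF in THF would release 18.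

**Step 12 (bromide at C10 with inversion).**
- What may go wrong: displacement next to the quaternary C11 may be slow, so that elimination towards C9, ionisation with methyl migration, or acid-induced ketal loss overtakes substitution.
- Fallback: activation and displacement are separated, setting out from 18 and coming back at 19. Tf2O and pyridine (CH2Cl2, −20 °C) would give the triflate F5. Its far better and much smaller leaving group should allow an SN2 reaction with soluble, unsolvated bromide (Bu4NBr, toluene, 0 → 40 °C) without a bulky phosphonium centre at C10.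

**Step 18 (tertiary bromide at C3).**
- What may go wrong: ionisation is slowed by the beta-chlorine, so proton loss from the cation, bromide attack on the wrong face, chlorine migration, or hydrogen bromide adding to or shifting the C7=C14 alkene may compete.
- Fallback: the oxygen detour is dropped and both halogens are added in one anti addition, setting out from 23 and coming back at 26. Tetrabutylammonium dichlorobromate (Bu4NBrCl2, CH2Cl2, −78 °C) should form the bromonium ion on the C2=C3 face anti to the pseudo-axial C7. Diaxial opening in the chair with C11 equatorial should then direct chloride to C2, as in additions to conformationally biased trisubstituted cyclohexenes. No compound outside the list is made on this way (F0).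

## Further compounds

F1 | step 11 | tert-butyldimethylsilyl ether of bromohydrin 16 | CC(=C)[C@]1(C(C)(C)[C@@H](O[Si](C)(C)C(C)(C)C)CBr)CCC2(OCCO2)C=C1
F2 | step 11 | C7 methyl ketone from F1 (isopropenyl C=CH2 cleaved to C=O, C6 and C10 spatially unchanged) | CC(=O)[C@]1(C(C)(C)[C@@H](O[Si](C)(C)C(C)(C)C)CBr)CCC2(OCCO2)C=C1
F3 | step 11 | spiro C7 ketone with C10 silyl ether, C1=C2 alkene and C3 ketal | O=C1CC[C@H](O[Si](C)(C)C(C)(C)C)C(C)(C)[C@]12CCC3(OCCO3)C=C2
F4 | step 11 | tert-butyldimethylsilyl ether of 18 | C=C1CC[C@H](O[Si](C)(C)C(C)(C)C)C(C)(C)[C@]12CCC3(OCCO3)C=C2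
F5 | step 12 | C10 trifluoromethanesulfonate of 18 | C=C1CC[C@H](OS(=O)(=O)C(F)(F)F)C(C)(C)[C@]12CCC3(OCCO3)C=C2
F0 | step 18 | none | none
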